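The earlier runs and the new flask stem from a simulated flask for an exercise, noise included.

In a one-step world the remainder R, the share of the charge not yet other capture product, would shrink at one steady rate k, and two times would tell the end: the time allowed, t, and the drain time τ = 1/k.

| flask | starting material | first nucleophile | second nucleophile | remark | time |
|---|---|---|---|---|---|
| teal | 0.012 M (in portions, 4) | 0.50 equiv | 2 equiv | run made earlier; portions every 2.0 s |  |
| blue | 0.012 M (in portions, 4) | 0.50 equiv | 3 equiv | run made earlier; portions every 2.0 s |  |
| ochre | 0.018 M (in portions, 4) | 0.50 equiv | 4 equiv | run made earlier; portions every 2.0 s |  |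
| flask | 0.012 M (in portions, 4) | 0.500 equiv | 4.00 equiv | the portions of starting material follow each other after 2.0 s, the first at the start | 10 min |

- teal (time / min: other capture product / %, target / %): 1.00: 58, 22; 2.00: 73, 10; 3.00: 84, 11; 4.00: 93, 3; 5.00: 96, 2; 6.00: 96, 1
- blue (time / min: other capture product / %, target / %): 0.417: 42, 25; 1.33: 82, 13; 2.00: 87, 6; 3.00: 94, 3; 5.00: 97, 4; 6.00: 101, 2
- ochre (time / min: other capture product / %, target / %): 1.33: 90, 6; 2.50: 96, 1; 4.00: 101, 2; 5.00: 100, 0; 6.00: 101, 0

(readings scatter by 1.5 percentage points)

- the reaction counts as stopped when no species that holds the starting material changes by six tenths of a point or more over the second half of the time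

* at 10 min, what has stopped the reaction, if anything has (the first nucleophile has run out first / the second nucleophile has run out first / forward and back rates have come level / all of the starting material has reacted / it is still moving)
* other capture product at 10 min, in percent of the starting material charged

The teal and blue runs match our flask in starting material and first nucleophile and differ in second nucleophile, so we read k from the fall of R in each:

teal: k = 0.597 /min with second nucleophile at 0.0240 M

blue: k = 0.878 /min at 0.0360 M

Per unit of second nucleophile these read 24.9 /M/min and 24.4 /M/min, so we treat the drain as pseudo-first-order in it, with mean κ = 24.6 /M/min. For our flask, at 0.0480 M: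

τ = 1/(κ × 0.0480 M) = 0.845 min

t/τ = 11.8

This drain time puts R at 0.270% by 5.00 min, below the stopping mark, so we expect the flask to have stopped.

The forecast says "all of the starting material has reacted", with 100% other capture product (range 98% to 101.5%), holding that “that nucleophile does not limit the outcome”.

The flask gives "all of the starting material has reacted", with >99.9% other capture product; at 5.00 min, target plus intermediate hold 0.195%.

    second nucleophile + intermediate → other capture product (k = 1.30 /M/s)
    first nucleophile + intermediate ⇌ target (K = 250 /M, k = 240 /M/s)
    starting material → intermediate (k = 0.960 /s)

The drain runs through the target's return: with the backward run from target removed, the same flask ends at 50.0% other capture product, not >99.9%.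

With 1.00 equiv of second nucleophile, τ stretches to 3.38 min and t/τ falls to 2.96. That reagent now shrinks one for one with R, so R = 1/(1 + t/τ), which leaves 74.7% other capture product. The computed neighbour gives 82.4%.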